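I chose to count these flasks per catalyst rather than per substrate, and to commit to that bet before seeing any of them.

| flask | substrate | reagent | free catalyst | remark | time |
|---|---|---|---|---|---|
| north-east | 0.55 M | 0.40 M | 0.50 mM | run made earlier |  |
| theta | 0.50 M | 0.400 M | 0.50 mM |  | 20 min |
| alpha | 0.80 M | 0.600 M | 0.50 mM |  | 20 min |
| epsilon | 1.0 M | 0.600 M | 0.12 mM |  | 20 min |
| beta | 0.30 M | 0.400 M | 0.50 mM |  | 20 min |
| zeta | 0.80 M | 0.400 M | 1.5 mM |  | 20 min |

north-east run (percent of the substrate charged)

| time / min | product / % | substrate / % |
|---|---|---|
| 0.500 | 1.4 | 98.3 |
| 0.833 | 0.7 | 97.4 |
| 1.33 | 2.4 | 97.8 |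
| 2.00 | 4.6 | 94.0 |
| 3.00 | 8.3 | 92.4 |
| 5.00 | 12.8 | 87.8 |
| 8.00 | 17.6 | 79.9 |

(standard deviation of a reading: 1 percentage point)

- the flasks put in order of amount of product, in percent of the substrate charged, best first, at 20 min (theta / alpha / epsilon / beta / zeta)
- the same order at 4.0 min (theta / alpha / epsilon / beta / zeta)
- the amount of product, in percent of the substrate charged of the flask you put first, at 20 min
- the amount of product, in percent of the substrate charged of the flask you put last, at 20 min

- no earlier run changes the charge of free catalyst; that part of a forecast is a guess

I took the north-east run in slow motion. Its first instants showed little: at 0.500 min the product read 1.4 %, and with a scatter of 1 percentage point I could not tell a delay from none. The middle was plainer. The catalyst charge was 0.0909 % of the substrate charge, yet by 8.00 min the product read 17.6 %, so each catalyst charged had gone round 194 times on average. That gave 24.2 /min as the pace, the product made per catalyst charged per minute, averaged from the start: the turnover frequency. It was a mean over a run that slowed, with 8.3 % gained in the first 3.00 min and 9.3 points in the last 5.00 min, and that single run could not say what lay behind the slowing.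

My rule was therefore this: with the pace held at its north-east value in every flask, the fraction of the substrate turned equals the pace, times catalyst charge over substrate charge, times time. Its proportionality to catalyst was a guess, and its indifference to substrate was my bet. The end needed a ceiling. Assuming one reagent per product, I put zeta's stop at 50.0 % of its substrate, with reagent as the limiting reagent, and my pace reached that ceiling at 11.0 min.

At 20 min I therefore had beta at 80.7 %, zeta at its ceiling, theta at 48.4 %, alpha at 30.3 % and epsilon at 5.81 %. Zeta's lead over theta was a thin 1.6 points. At 4.0 min I had zeta at 18.2 %, ahead of beta at 16.1 %, with theta, alpha and epsilon following in that sequence.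

The forecast differed from mine. It gave zeta > alpha > beta > theta > epsilon at 20 min and zeta > alpha > beta > theta > epsilon at 4.0 min, with 43 % for its first flask and 15 % for its last, and it said: “One run cannot separate the orders, so they are assumed.”

The flasks gave beta > zeta > theta > alpha > epsilon at 20 min and zeta > beta > theta > alpha > epsilon at 4.0 min, the sequences I had reckoned, with beta at 64.9 %, below my figure, and epsilon at 7.53 %.

    catalyst intermediate D → free catalyst + product (k = 94.0 /min)
    reagent + catalyst intermediate B ⇌ catalyst intermediate C (K = 0.820 /M, k = 250 /M/min)
    catalyst intermediate A → catalyst intermediate B (k = 110 /min)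
    substrate + free catalyst → catalyst intermediate A (k = 380 /M/min)
    catalyst intermediate C → released group + catalyst intermediate D (k = 1400 /min)

Epsilon's own pace, per catalyst charged and averaged from the start to 20.0 min, came to 31.4 /min, above the 24.2 /min I had carried. I then took the neighbouring flask, which was epsilon with its catalyst raised to 0.480 mM, a factor of 4.00. Epsilon's pace gave it 30.1 %. That flask gave 27.9 %, a pace of 29.0 /min, with 72 % of its substrate and 54 % of its reagent still unbound.

The data are simulated for an exercise; scatter was added.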